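With the heptane chain numbered so that C3 carries the free hydroxyl and C5 the acetoxy group, the C3(OH)–C4H2–C5(OAc) unit of the anti-1,3-diol monoacetate is read as an aldol adduct that has undergone a Tishchenko redox-esterification. Everything rests on the C4–C5 bond: a catalytic enantioselective Mukaiyama aldol joins the terminal silyl enol ether of O-benzylzingerone (C1–C4 plus one guaiacyl ring) to O-benzyl-dihydroconiferyl aldehyde (C5–C7 plus the other ring) and sets C5 in the same operation. The precursor is therefore two achiral, open-chain halves drawn from the same guaiacylpropanoid pool. An Evans–Tishchenko reduction with acetaldehyde then relays C5 to C3 and places the acetate on the C5 oxygen.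

Key step: step 5

Remark on the chemistry: the facial sense assigned to the tryptophan-derived catalyst (Re-face attack with the (S)-amino acid) is taken from its usual transition-state model; it should be confirmed on 9 by Mosher ester analysis, and the catalyst from (R)-tryptophan is to be used if the opposite sense is found.

Step 1
Reactants: 1 zingerone, 4-(4-hydroxy-3-methoxyphenyl)butan-2-one
Product: 2 4-[4-(benzyloxy)-3-methoxyphenyl]butan-2-one
Conditions: BnBr, K2CO3, DMF, rt
Reagents that add atoms: benzyl bromide, BrCc1ccccc1
Why: Williamson ether synthesis, in which carbonate ionises only the phenol and the phenoxide displaces bromide from benzyl bromide (SN2) while the ketone is not enolised by this weak base.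

Step 2
Reactants: 2 4-[4-(benzyloxy)-3-methoxyphenyl]butan-2-one
Product: 4 2-(trimethylsilyloxy)-4-[4-(benzyloxy)-3-methoxyphenyl]but-1-ene, via lithium enolate 3 (not isolated)
Conditions: LDA (commercial solution), THF, −78 °C; TMSCl, −78 °C to 0 °C; non-aqueous work-up (pentane, filtration), used crude
Reagents that add atoms: chlorotrimethylsilane, C[Si](C)(C)Cl
Why: Kinetic deprotonation by the hindered amide base at −78 °C takes the less hindered methyl protons to give the terminal enolate 3, which chlorotrimethylsilane traps on oxygen (silyl enol ether formation) before it can equilibrate to the internal enolate.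

Step 3
Reactants: 5 dihydroconiferyl alcohol, 3-(4-hydroxy-3-methoxyphenyl)propan-1-ol
Product: 6 3-[4-(benzyloxy)-3-methoxyphenyl]propan-1-ol
Conditions: BnBr, K2CO3, DMF, rt
Reagents that add atoms: benzyl bromide, BrCc1ccccc1
Why: Chemoselective Williamson ether synthesis, since carbonate ionises the phenol but not the primary alcohol, so that only the phenoxide is benzylated.

Step 4
Reactants: 6 3-[4-(benzyloxy)-3-methoxyphenyl]propan-1-ol
Product: 7 3-[4-(benzyloxy)-3-methoxyphenyl]propanal
Conditions: Dess–Martin periodinane, CH2Cl2, 0 °C to rt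
Reagents that add atoms: none
Why: Dess–Martin oxidation converts the primary alcohol into the aldehyde by ligand exchange at iodine(V) and loss of acetic acid, without over-oxidation and without touching the aryl ethers.

Step 5
Reactants: 4 2-(trimethylsilyloxy)-4-[4-(benzyloxy)-3-methoxyphenyl]but-1-ene, 7 3-[4-(benzyloxy)-3-methoxyphenyl]propanal
Product: 9 (5S)-1,7-bis[4-(benzyloxy)-3-methoxyphenyl]-5-hydroxyheptan-3-one, via silyl aldol 8 (not isolated)
Conditions: B-n-butyl oxazaborolidinone from N-tosyl-(S)-tryptophan (20 mol%), EtCN, −78 °C; then 1 M HCl, THF, 0 °C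
Reagents that add atoms: none
Why: Catalytic enantioselective Mukaiyama aldol addition: the boron Lewis acid binds the formyl oxygen of 7 anti to its alkyl chain, the terminal sp2 carbon of 4 (C4) adds to the carbonyl carbon (C5) through an open transition state, and silyl transfer to the boron aldolate releases the catalyst and gives silyl ether 8, which dilute acid cleaves to 9. The closest known reaction type is the chiral (acyloxy)borane- or oxazaborolidinone-catalysed aldol of methyl ketone enol silanes with aliphatic aldehydes. No ring is closed. The only new stereocentre, C5, is controlled by the catalyst: the indole ring of the tryptophan unit stacks against one face of the bound C=O and leaves the Re face open, which corresponds to 5S. The step needs C4 rather than C2 of the ketone as nucleophile, which the preformed terminal enol silane secures, and addition to the aldehyde rather than aldehyde self-condensation, which the neutral conditions at −78 °C secure because 7 is not enolised there; the benzyl ethers keep acidic phenols away from the Lewis acid.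

Step 6
Reactants: 9 (5S)-1,7-bis[4-(benzyloxy)-3-methoxyphenyl]-5-hydroxyheptan-3-one
Product: 11 (3S,5S)-5-acetoxy-1,7-bis[4-(benzyloxy)-3-methoxyphenyl]heptan-3-ol, via hemiacetal 10 (not isolated)
Conditions: MeCHO (8 equiv, freshly distilled), SmI2 (30 mol%), THF, −10 °C
Reagents that add atoms: acetaldehyde, CC=O
Why: Evans–Tishchenko reduction, in which samarium(III) holds the C3 ketone and the hemiacetal 10 formed from the C5 hydroxyl and acetaldehyde in a chair-like six-membered transition state, so that the hemiacetal hydrogen is delivered intramolecularly to the ketone face that gives the 1,3-anti (3S) alcohol while the hemiacetal becomes the C5 acetate.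

Step 7
Reactants: 11 (3S,5S)-5-acetoxy-1,7-bis[4-(benzyloxy)-3-methoxyphenyl]heptan-3-ol
Product: 12 (3S,5S)-5-acetoxy-1,7-bis(4-hydroxy-3-methoxyphenyl)heptan-3-ol
Conditions: H2 (1 atm), 10% Pd/C, EtOAc, rt
Reagents that add atoms: none
Why: Catalytic hydrogenolysis cleaves the two benzylic C–O bonds of the aryl benzyl ethers under neutral conditions that leave the secondary acetate, the free alcohol and both stereocentres untouched, and a 1,3-acyl shift, should it occur, is degenerate because the diol core is C2-symmetric.

Compound list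
1 | zingerone, 4-(4-hydroxy-3-methoxyphenyl)butan-2-one | CC(=O)CCc1ccc(O)c(OC)c1 | starting material
2 | 4-[4-(benzyloxy)-3-methoxyphenyl]butan-2-one | CC(=O)CCc1ccc(OCc2ccccc2)c(OC)c1 | intermediate
3 | lithium 4-[4-(benzyloxy)-3-methoxyphenyl]but-1-en-2-olate (not isolated) | [Li+].[O-]C(=C)CCc1ccc(OCc2ccccc2)c(OC)c1 | intermediate
4 | 2-(trimethylsilyloxy)-4-[4-(benzyloxy)-3-methoxyphenyl]but-1-ene | C=C(CCc1ccc(OCc2ccccc2)c(OC)c1)O[Si](C)(C)C | intermediate
5 | dihydroconiferyl alcohol, 3-(4-hydroxy-3-methoxyphenyl)propan-1-ol | OCCCc1ccc(O)c(OC)c1 | starting material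
6 | 3-[4-(benzyloxy)-3-methoxyphenyl]propan-1-ol | OCCCc1ccc(OCc2ccccc2)c(OC)c1 | intermediate
7 | 3-[4-(benzyloxy)-3-methoxyphenyl]propanal | O=CCCc1ccc(OCc2ccccc2)c(OC)c1 | intermediate
8 | (5S)-1,7-bis[4-(benzyloxy)-3-methoxyphenyl]-5-(trimethylsilyloxy)heptan-3-one (not isolated) | O=C(CCc1ccc(OCc2ccccc2)c(OC)c1)C[C@@H](O[Si](C)(C)C)CCc1ccc(OCc2ccccc2)c(OC)c1 | intermediate
9 | (5S)-1,7-bis[4-(benzyloxy)-3-methoxyphenyl]-5-hydroxyheptan-3-one | O=C(CCc1ccc(OCc2ccccc2)c(OC)c1)C[C@@H](O)CCc1ccc(OCc2ccccc2)c(OC)c1 | intermediate
10 | (5S)-1,7-bis[4-(benzyloxy)-3-methoxyphenyl]-5-(1-hydroxyethoxy)heptan-3-one, samarium-bound in the flask, hemiacetal carbon unassigned (not isolated) | O=C(CCc1ccc(OCc2ccccc2)c(OC)c1)C[C@@H](OC(C)O)CCc1ccc(OCc2ccccc2)c(OC)c1 | intermediate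
11 | (3S,5S)-5-acetoxy-1,7-bis[4-(benzyloxy)-3-methoxyphenyl]heptan-3-ol | COc1cc(CC[C@H](O)C[C@H](CCc2ccc(OCc3ccccc3)c(OC)c2)OC(C)=O)ccc1OCc1ccccc1 | intermediate
12 | (3S,5S)-5-acetoxy-1,7-bis(4-hydroxy-3-methoxyphenyl)heptan-3-ol | COc1cc(CC[C@H](O)C[C@H](CCc2ccc(O)c(OC)c2)OC(C)=O)ccc1O | target

Total step count: 7.
Longest linear sequence: 5 steps (1 → 2 → 4 → 9 → 11 → 12, or equally 5 → 6 → 7 → 9 → 11 → 12).

Steps most likely to fail

Step 5 (key step). Enantiofacial discrimination on the unbranched, enolisable aldehyde may be incomplete, or catalyst turnover may stall, so that 9 would be formed with too low an enantiomeric purity for a single-enantiomer target. The fallback sets out from 2 and 7 and comes back to the route at 11; it keeps the C4–C5 aldol bond but moves all stereocontrol to a later hydrogenation.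
- The lithium enolate 3 (LDA, THF, −78 °C, no silyl quench) is added to 7 to give the racemic aldol 1,7-bis[4-(benzyloxy)-3-methoxyphenyl]-5-hydroxyheptan-3-one F1.
- Dess–Martin oxidation should give the symmetrical diketone 1,7-bis[4-(benzyloxy)-3-methoxyphenyl]heptane-3,5-dione F2.
- Noyori asymmetric hydrogenation (H2 under pressure, Ru(II)–(S)-BINAP dichloride, MeOH/CH2Cl2, 50 °C) should reduce both carbonyls under catalyst control to the anti-diol (3S,5S)-1,7-bis[4-(benzyloxy)-3-methoxyphenyl]heptane-3,5-diol F3. Mismatched reductions end mainly in the meso diol, which is a separable diastereomer, so the enantiomeric purity of F3 is amplified.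
- Trimethyl orthoacetate with catalytic PPTS in CH2Cl2 should give the cyclic orthoester (4S,6S)-4,6-bis{2-[4-(benzyloxy)-3-methoxyphenyl]ethyl}-2-methoxy-2-methyl-1,3-dioxane F4, which aqueous acetic acid opens to 11. Only one monoacetate can form because the two hydroxyls of F3 are homotopic.

Step 6. Retro-aldol fragmentation of the samarium aldolate, or consumption of acetaldehyde by self-condensation, may stall the intramolecular hydride transfer. The fallback sets out from 9 and comes back to the route at 12; hydride is delivered from an external reagent and the acetate is put on last.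
- Hydrogenolysis (H2, Pd/C, EtOAc) should give (5S)-5-hydroxy-1,7-bis(4-hydroxy-3-methoxyphenyl)heptan-3-one F5.
- Saksena–Evans reduction (Me4NBH(OAc)3, MeCN/AcOH, −30 °C), with hydride delivered from the borohydride bound to the C5 oxygen, should give the anti-diol (3S,5S)-1,7-bis(4-hydroxy-3-methoxyphenyl)heptane-3,5-diol F6.
- Trimethyl orthoacetate with catalytic PPTS should convert the 1,3-diol into the cyclic orthoester (4S,6S)-4,6-bis[2-(4-hydroxy-3-methoxyphenyl)ethyl]-2-methoxy-2-methyl-1,3-dioxane F7, and aqueous acetic acid should open it to 12. The phenols cannot form the six-membered orthoester and should be released unchanged on hydrolysis.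

Step 2. Partial equilibration to the internal enolate would erode the regiochemical purity of 4, and the terminal trimethylsilyl enol ether may hydrolyse during isolation. The fallback sets out from 2 and comes back to the route at 9; it avoids any preformed enolate. Ketone 2 (in excess, recovered) and 7 (added slowly) are combined in a direct enamine-catalysed aldol reaction with (S)-proline or an (S)-prolinamide in DMSO/CHCl3 at 4 °C. The enamine should form on the methyl side and add to the Re face of the aldehyde through the hydrogen-bonded chair-like transition state, which gives 9 with the 5S configuration. No new isolated compound arises.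

Further compounds
F1 | step 5 | racemic 1,7-bis[4-(benzyloxy)-3-methoxyphenyl]-5-hydroxyheptan-3-one | O=C(CCc1ccc(OCc2ccccc2)c(OC)c1)CC(O)CCc1ccc(OCc2ccccc2)c(OC)c1
F2 | step 5 | 1,7-bis[4-(benzyloxy)-3-methoxyphenyl]heptane-3,5-dione | O=C(CCc1ccc(OCc2ccccc2)c(OC)c1)CC(=O)CCc1ccc(OCc2ccccc2)c(OC)c1
F3 | step 5 | (3S,5S)-1,7-bis[4-(benzyloxy)-3-methoxyphenyl]heptane-3,5-diol | COc1cc(CC[C@H](O)C[C@H](CCc2ccc(OCc3ccccc3)c(OC)c2)O)ccc1OCc1ccccc1
F4 | step 5 | (4S,6S)-4,6-bis{2-[4-(benzyloxy)-3-methoxyphenyl]ethyl}-2-methoxy-2-methyl-1,3-dioxane | COc1cc(CC[C@H]2C[C@H](CCc3ccc(OCc4ccccc4)c(OC)c3)OC(C)(OC)O2)ccc1OCc1ccccc1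
F5 | step 6 | (5S)-5-hydroxy-1,7-bis(4-hydroxy-3-methoxyphenyl)heptan-3-one | O=C(CCc1ccc(O)c(OC)c1)C[C@@H](O)CCc1ccc(O)c(OC)c1
F6 | step 6 | (3S,5S)-1,7-bis(4-hydroxy-3-methoxyphenyl)heptane-3,5-diol | COc1cc(CC[C@H](O)C[C@H](CCc2ccc(O)c(OC)c2)O)ccc1O
F7 | step 6 | (4S,6S)-4,6-bis[2-(4-hydroxy-3-methoxyphenyl)ethyl]-2-methoxy-2-methyl-1,3-dioxane | COc1cc(CC[C@H]2C[C@H](CCc3ccc(O)c(OC)c3)OC(C)(OC)O2)ccc1O
F0 | step 2 | none | none
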